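I began from a one-step world, in which each pre-initiator starts a chain at once and each unit of free monomer fed joins one; that gives lengths of 10.0 for red and 7.14 for green.

| setting | red | green |
|---|---|---|
| free monomer | 14 mM (fed, over 5.0 min) | 10 mM (fed, over 5.0 min) |
| pre-initiator | 1.4 mM | 1.4 mM |
| time | 5.0 min | 5.0 min |

    free monomer + initiator → living end + monomer in chains (k1 = 2.68 /M/s)
    free monomer + living end → monomer in chains + living end, rate k2*[living end]*[free monomer] (k2 = 18.3 /M/s)
    pre-initiator → initiator (k3 = 0.0116 /s)

* which of the two ends with the longer chains by the average number of monomer units in a chain (chains begun, living or dead) ("neither" if they lie within 10%) (red / green / neither)
* average number of monomer units in a chain (chains begun, living or dead) at the end, red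
* average number of monomer units in a chain (chains begun, living or dead) at the end, green

- the average divides the monomer in chains by the number of chains begun, living and dead together
- run time (red): 5.0 min

The pre-initiator has a half-life of 0.996 min, shorter than the dosing time of 5.0 min, so I treated its charge as available initiator. With that charge counted as living ends, the pseudo-first-order uptake of free monomer by step 2 takes 0.651 min, again shorter than the dosing time, so I let uptake balance the feed. In this estimate the free monomer stood at uptake time over dosing time as a fraction of its charge: 0.130 in red and green alike.

Next I integrated the rate that counts chains. The logarithm of the unstarted initiator falls at k1 times the free monomer, and at the balanced level this sums over the dosing time to an exponent: k1 over k2, times the charge of free monomer over that of pre-initiator. That exponent was 1.46 for red and 1.05 for green, so the fractions started were 0.769 and 0.649.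

The weak link was counting the whole charge as living ends. I reforged it by dividing each exponent by its fraction, which gave 0.851 for red and 0.801 for green: the started fraction. My estimate of the free monomer left became 0.153 of the charge for red and 0.163 for green. Length is the charge ratio, times the fraction not left free, over the started fraction: 9.95 for red and 7.47 for green. My choice was red.

The forecast gave red, with 10.3 and 7.9, holding that “the average length follows the monomer fed”.

The simulation gave red, with 10.3 for red and 7.86 for green.

In red at 5.00 min, the half-life of free monomer by step 2 was 0.57 min, shorter than the dosing time, and free monomer stood at 18.0% of its charge. Living ends stood at 0.797 of the pre-initiator charge, against my started fraction of 0.851. For the flask like red but with 0.35 mM of pre-initiator, my reckoning gave a started fraction of 0.997, free monomer left at 0.522 of its charge, and a length of 19.2. The computed flask gave 54% of its free monomer left, living ends at 0.920 of its pre-initiator charge, and a length of 19.9.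

The rate constants belong to no real substance; the flask was simulated.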